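**Plan**
- Retrosynthesis first cuts the two aryl ketone bonds C(=O)–C1 of the 2,4-dihydroxyphenyl rings (one at the C3 carbonyl, one at the end of the C5 chain). This leaves a trans-2-aryl-2,3-dihydrobenzofuran with an ester on C3 and a propanoate chain on C5.
- Enabling feature: in the five-membered ring O1–C2–C3–C3a–C7a, C3 is bonded both to arene carbon C3a and to an exocyclic carbonyl carbon. Putting that carbon back between C3 and C3a gives the six-membered ring O1–C2–C3–C4–C4a–C8a of a flavanone, so C3–C3a is cut next (retro 1,2-aryl shift).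
- The flavanone is cut at C2–C1' (aryl conjugate addition to a chromone) and the chromone at C6–CH2 (sp2–sp3 cross-coupling on 6-bromochromone).
- Forward: the benzopyranone bicycle is bought, the C6 chain is joined, the C2 aryl ring is added and the pyranone is contracted to the dihydrofuran. The sulfonate is then exchanged for MOM, both esters pass through Weinreb amides to the two resorcinol ketones in one operation, and five MOM groups are removed.
- Stereochemistry: C2 (S) comes from the chiral Pd/PyOx catalyst. C3 (S) is relayed from C2 in the ring contraction and is also the favoured trans epimer. Later steps keep contact with base short and cold so that C2–O1 is not opened.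

Key step: step 4

Assumption: the PyOx ligand is taken to differentiate the faces of a chromone as it does those of a 3-substituted cyclohexenone, which makes the (R)-ligand the one leading to the (2S)-flavanone; if the CD sign of the flavanone says otherwise, the (S)-ligand is used and nothing else changes.

**Step 1**
Reactants: 1 6-bromochromone (6-bromo-4H-chromen-4-one); 2 methyl 3-bromopropanoate
Product: 4 methyl 3-(4-oxo-4H-chromen-6-yl)propanoate, via (3-methoxy-3-oxopropyl)zinc bromide 3 (not isolated)
Conditions: 2, Zn dust (TMSCl/BrCH2CH2Br activated), LiCl, THF, 50 °C; then 1, Pd(OAc)2 (2 mol%), SPhos (4 mol%), THF, 25→40 °C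
Reagents that add atoms: none
Why: Negishi coupling of an aryl bromide with a chelate-stabilised zinc homoenolate is well established, needs no base (so the base-sensitive pyranone ring is not opened) and uses a nucleophile too mild to add to the enone or to the ester.

**Step 2**
Reactants: 5 4-hydroxyphenylboronic acid
Product: 6 4-(tosyloxy)phenylboronic acid
Conditions: TsCl (1.05 equiv), Na2CO3, THF–H2O, 0 °C→rt; acidic work-up
Reagents that add atoms: p-toluenesulfonyl chloride, Cc1ccc(cc1)S(=O)(=O)Cl
Why: Schotten–Baumann sulfonylation takes place at the phenoxide oxygen, while the boronic acid is only converted reversibly into its boronate and comes back on acidification.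

**Step 3**
Reactants: 4 methyl 3-(4-oxo-4H-chromen-6-yl)propanoate; 6 4-(tosyloxy)phenylboronic acid
Product: 7 (2S)-6-(3-methoxy-3-oxopropyl)-4'-tosyloxyflavanone
Conditions: Pd(OCOCF3)2 (5 mol%), (R)-t-BuPyOx (6 mol%), NH4PF6 (30 mol%), H2O (5 equiv), ClCH2CH2Cl, 60 °C, air; recrystallisation to raise the ee if needed
Reagents that add atoms: none
Why: Palladium(II)/PyOx-catalysed asymmetric conjugate addition of arylboronic acids is documented for chromones: the aryl–Pd species inserts C2=C3 on the face left open by the tert-butyl group of the ligand, which sets C2 as S under catalyst control, and protonolysis of the Pd enolate in a neutral to weakly acidic medium avoids the retro-oxa-Michael opening that would racemise the flavanone.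

**Step 4**
Reactants: 7 (2S)-6-(3-methoxy-3-oxopropyl)-4'-tosyloxyflavanone
Product: 10 methyl (2S,3S)-5-(3-methoxy-3-oxopropyl)-2-(4-tosyloxyphenyl)-2,3-dihydro-1-benzofuran-3-carboxylate (trans diester), via 4-methoxy-2H-chromene enol ether 8 (not isolated), via C3-iodanyl dimethyl ketal 9 (not isolated)
Conditions: PhI(OAc)2 (1.2 equiv), HC(OMe)3 (solvent), conc. H2SO4 (cat.), 0 °C→rt
Reagents that add atoms: trimethyl orthoformate, COC(OC)OC
Why: Acid and orthoformate turn the C4 ketone of 7 into enol ether 8, whose C3 attacks the iodine(III) centre on the face opposite the pseudo-equatorial C2 aryl group, and methanol adds to the resulting C4 oxocarbenium ion to give the 2,3-trans iodane ketal 9. In 9 the equatorial C3–I bond is antiperiplanar to the ring bond C4–C4a, so the ketal oxygens push C4a across to C3 through a bridged phenonium ion while iodobenzene departs, and the dimethoxycarbenium ion left at old C4 is demethylated to the methyl ester. The closest known reaction type is this very one, the iodine(III)- or thallium(III)-mediated oxidative 1,2-aryl shift of aryl ketone enol ethers, which on flavanones is an established entry to trans methyl 2-aryl-2,3-dihydrobenzofuran-3-carboxylates. The ring O1–C2–C3–C3a–C7a is closed by ring contraction (C3–C3a is made as C4–C4a breaks, six members to five), not by attack of a chain end on an acceptor. C2 takes no part and stays S, while C3 is fixed by substrate control from C2, since anti iodination followed by inversion in the shift places the ester trans to the aryl group (3S), the epimer that is also favoured at equilibrium. The step needs migration of C4a to outrun migration of the C2 aryl group (isoflavone pathway) and loss of the C2 hydrogen (flavone pathway); O1 on C8a, ortho to the migrating carbon, stabilises the phenonium ion, the tosyloxy group makes the C2 aryl ring a poor migrating group, and the acidic medium keeps the flavanone from opening to the chalcone.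

**Step 5**
Reactants: 10 trans diester tosylate
Product: 11 methyl (2S,3S)-2-(4-hydroxyphenyl)-5-(3-methoxy-3-oxopropyl)-2,3-dihydro-1-benzofuran-3-carboxylate
Conditions: Mg turnings (10 equiv), MeOH–THF, 0 °C→rt, ultrasound; poured into cold 1 M HCl
Reagents that add atoms: none
Why: Magnesium in methanol cleaves aryl sulfonates by single-electron transfer into the S–O bond (dissolving-metal desulfonylation), the methyl esters see only degenerate exchange with methoxide, and the one base-sensitive site, C3–H, can at worst epimerise back to the favoured trans isomer because expulsion of O1 from a C3 enolate is the reverse of a 5-endo-trig closure and has poor orbital overlap.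

**Step 6**
Reactants: 11 phenol diester
Product: 12 methyl (2S,3S)-5-(3-methoxy-3-oxopropyl)-2-[4-(methoxymethoxy)phenyl]-2,3-dihydro-1-benzofuran-3-carboxylate
Conditions: MOMCl (1.5 equiv), i-Pr2NEt, CH2Cl2, 0 °C→rt
Reagents that add atoms: chloromethyl methyl ether, COCCl
Why: O-alkylation of a phenol with MOMCl under a hindered amine base is routine, the base is too weak to touch C3–H, and the acetal masks the phenoxide that could otherwise push open C2–O1 in the organolithium step and later leaves together with the other four MOM groups.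

**Step 7**
Reactants: 12 MOM diester
Product: 13 (2S,3S)-N-methoxy-5-{3-[methoxy(methyl)amino]-3-oxopropyl}-2-[4-(methoxymethoxy)phenyl]-N-methyl-2,3-dihydro-1-benzofuran-3-carboxamide (bis-Weinreb amide)
Conditions: MeNHOMe·HCl (6 equiv), AlMe3 (6 equiv), CH2Cl2, 0→35 °C; Rochelle salt work-up
Reagents that add atoms: N,O-dimethylhydroxylamine hydrochloride, CNOC.Cl
Why: Aluminium-amide aminolysis of esters (Weinreb amide formation) is driven by Lewis acid activation and not by base, so both the unhindered and the α-branched ester should be converted without enolate chemistry at C3, and MOM ethers and p-alkoxybenzyl-type ethers are known to tolerate the reagent near room temperature.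

**Step 8**
Reactants: 14 4-bromoresorcinol
Product: 15 1-bromo-2,4-bis(methoxymethoxy)benzene
Conditions: MOMCl (2.5 equiv), i-Pr2NEt, CH2Cl2, 0 °C→rt
Reagents that add atoms: chloromethyl methyl ether, COCCl
Why: Double O-alkylation of the resorcinol with MOMCl gives acetals that withstand butyllithium, stabilise the ortho-lithio species by chelation and fall off under mild acid.

**Step 9**
Reactants: 13 bis-Weinreb amide; 15 1-bromo-2,4-bis(methoxymethoxy)benzene
Product: 18 1-[2,4-bis(methoxymethoxy)phenyl]-3-{(2S,3S)-3-[2,4-bis(methoxymethoxy)benzoyl]-2-[4-(methoxymethoxy)phenyl]-2,3-dihydro-1-benzofuran-5-yl}propan-1-one, via 2,4-bis(methoxymethoxy)phenyllithium 16 (not isolated), via dilithium bis(hemiaminal) adduct 17 (not isolated)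
Conditions: 15 (3.2 equiv), n-BuLi (3.0 equiv), THF, −78 °C; then 13, −78→−40 °C; AcOH/THF quench at −78 °C
Reagents that add atoms: none
Why: Bromine–lithium exchange followed by aryllithium addition to Weinreb amides is a standard aryl ketone synthesis, the chelated tetrahedral adduct 17 cannot add a second aryl group and has no acidifying carbonyl next to C3, and the cold acetic acid quench releases both ketones only in a non-basic medium, so C2 and C3 are kept.

**Step 10**
Reactants: 18 penta-MOM diketone
Product: 19 1-(2,4-dihydroxyphenyl)-3-[(2S,3S)-3-(2,4-dihydroxybenzoyl)-2-(4-hydroxyphenyl)-2,3-dihydro-1-benzofuran-5-yl]propan-1-one (CNP0136359.1)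
Conditions: 3 M aq HCl–MeOH–THF (1:4:1), 40 °C
Reagents that add atoms: none
Why: Acid-catalysed acetal exchange with methanol removes phenolic MOM ethers under mild conditions, ionisation of C2–O1 is held back by the electron-withdrawing aroyl group on the neighbouring C3, no base is present, and any acid enolisation at C3 can only return to the favoured trans isomer.

**Compound list**
1 | 6-bromochromone | O=c1ccoc2ccc(Br)cc12 | starting material
2 | methyl 3-bromopropanoate | COC(=O)CCBr | starting material
3 | (3-methoxy-3-oxopropyl)zinc bromide | COC(=O)CC[Zn]Br | intermediate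
4 | methyl 3-(4-oxo-4H-chromen-6-yl)propanoate | COC(=O)CCc1ccc2occc(=O)c2c1 | intermediate
5 | 4-hydroxyphenylboronic acid | OB(O)c1ccc(O)cc1 | starting material
6 | 4-(tosyloxy)phenylboronic acid | Cc1ccc(cc1)S(=O)(=O)Oc1ccc(cc1)B(O)O | intermediate
7 | (2S)-6-(3-methoxy-3-oxopropyl)-4'-tosyloxyflavanone | COC(=O)CCc1ccc2c(c1)C(=O)C[C@@H](c1ccc(OS(=O)(=O)c3ccc(C)cc3)cc1)O2 | intermediate
8 | methyl 3-[(2S)-4-methoxy-2-(4-tosyloxyphenyl)-2H-chromen-6-yl]propanoate (enol ether) | COC(=O)CCc1ccc2c(c1)C(OC)=C[C@@H](c1ccc(OS(=O)(=O)c3ccc(C)cc3)cc1)O2 | intermediate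
9 | methyl 3-{(2R,3R)-3-[acetoxy(phenyl)-λ3-iodanyl]-4,4-dimethoxy-2-(4-tosyloxyphenyl)chroman-6-yl}propanoate (iodine and aryl trans; C2 unchanged in space) | COC(=O)CCc1ccc2c(c1)C(OC)(OC)[C@H](I(OC(C)=O)c1ccccc1)[C@@H](c1ccc(OS(=O)(=O)c3ccc(C)cc3)cc1)O2 | intermediate
10 | methyl (2S,3S)-5-(3-methoxy-3-oxopropyl)-2-(4-tosyloxyphenyl)-2,3-dihydro-1-benzofuran-3-carboxylate | COC(=O)CCc1ccc2c(c1)[C@H](C(=O)OC)[C@@H](c1ccc(OS(=O)(=O)c3ccc(C)cc3)cc1)O2 | intermediate
11 | methyl (2S,3S)-2-(4-hydroxyphenyl)-5-(3-methoxy-3-oxopropyl)-2,3-dihydro-1-benzofuran-3-carboxylate | COC(=O)CCc1ccc2c(c1)[C@H](C(=O)OC)[C@@H](c1ccc(O)cc1)O2 | intermediate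
12 | methyl (2S,3S)-5-(3-methoxy-3-oxopropyl)-2-[4-(methoxymethoxy)phenyl]-2,3-dihydro-1-benzofuran-3-carboxylate | COC(=O)CCc1ccc2c(c1)[C@H](C(=O)OC)[C@@H](c1ccc(OCOC)cc1)O2 | intermediate
13 | (2S,3S) bis-Weinreb amide of 12 | CON(C)C(=O)CCc1ccc2c(c1)[C@H](C(=O)N(C)OC)[C@@H](c1ccc(OCOC)cc1)O2 | intermediate
14 | 4-bromoresorcinol | Oc1ccc(Br)c(O)c1 | starting material
15 | 1-bromo-2,4-bis(methoxymethoxy)benzene | COCOc1ccc(Br)c(OCOC)c1 | intermediate
16 | 2,4-bis(methoxymethoxy)phenyllithium | [Li]c1ccc(OCOC)cc1OCOC | intermediate
17 | dilithium bis(hemiaminal) adduct of 13 with two equivalents of 16 (carbinolamine centres undefined) | [Li+].[Li+].COCOc1ccc(c(OCOC)c1)C([O-])(N(C)OC)CCc1ccc2c(c1)[C@H](C([O-])(N(C)OC)c1ccc(OCOC)cc1OCOC)[C@@H](c1ccc(OCOC)cc1)O2 | intermediate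
18 | (2S,3S) penta-MOM diketone | COCOc1ccc(c(OCOC)c1)C(=O)CCc1ccc2c(c1)[C@H](C(=O)c1ccc(OCOC)cc1OCOC)[C@@H](c1ccc(OCOC)cc1)O2 | intermediate
19 | 1-(2,4-dihydroxyphenyl)-3-[(2S,3S)-3-(2,4-dihydroxybenzoyl)-2-(4-hydroxyphenyl)-2,3-dihydro-1-benzofuran-5-yl]propan-1-one | O=C(CCc1ccc2c(c1)[C@H](C(=O)c1ccc(O)cc1O)[C@@H](c1ccc(O)cc1)O2)c1ccc(O)cc1O | target

Total step count: 10. Longest linear sequence: 8 steps (1, 3, 4, 5, 6, 7, 9, 10).

**Steps most likely to fail**

**Step 4.** The C3 iodane may lose the C2 hydrogen (dehydrogenation to the flavone), may be displaced at C3 by methanol, or the C2 aryl ring may migrate in place of C4a.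
- The fallback keeps the same C4a shift but drives it with a carbene. It sets out from 7 and comes back at 10.
- The lithium enolate of 7 (LiHMDS, THF, −78 °C, kept cold to hold back β-elimination of O1) is acylated with 2,2,2-trifluoroethyl trifluoroacetate to the 3-trifluoroacetylflavanone F1.
- Deacylative diazo transfer (MsN3, Et3N, MeCN, rt) should give the 3-diazoflavanone F2.
- Irradiation at 365 nm in methanol starts a Wolff rearrangement in which C4a moves from C4 to C3, and the ring-contracted ketene F3 is trapped by methanol.
- Protonation of the resulting enol may give part of the material as the cis ester F4, which catalytic DBU in CH2Cl2 should equilibrate to the trans ester 10.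

**Step 9.** The aryllithium may deprotonate C3 in place of adding, or addition may stall at the hindered C3 amide so that only the side-chain ketone forms.
- The fallback replaces polar addition by a non-basic cross-coupling. It sets out from 12 and comes back at 18.
- Treatment of 12 with AlMe3/EtSH (CH2Cl2, 0 °C→rt) should give the bis(S-ethyl thioester) F5.
- Aryllithium 16 is transmetallated with ZnCl2 to 2,4-bis(methoxymethoxy)phenylzinc chloride F6.
- A double Fukuyama coupling (PdCl2(PPh3)2, THF–toluene, rt) joins both acyl groups to the aryl rings and gives 18.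

**Step 5.** Methoxide that builds up in the medium, together with the freed 4'-phenoxide, may open C2–O1 with erosion of configuration, or S–O cleavage may stall.
- The fallback masks the phenol as a C–Br bond and unmasks it without base. It sets out from 4 and comes back at 11.
- Conjugate addition of commercial 4-bromophenylboronic acid to 4 under the conditions of step 3 should give the (2S)-4'-bromoflavanone F7.
- The iodine(III) ring contraction of step 4 then runs through the enol ether F8 and the iodane ketal F9 to the bromo diester F10. The bromophenyl ring is as poor a migrating group as the tosyloxyphenyl ring.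
- Miyaura borylation (B2pin2, KOAc, Pd(dppf)Cl2, dioxane, 80 °C) gives the pinacol boronate F11.
- Aqueous Oxone in acetone at rt oxidises the C–B bond to the phenol 11.

**Further compounds**
F1 | step 4 | 3-trifluoroacetyl derivative of 7 (C2 as in 7, C3 epimers or enol) | COC(=O)CCc1ccc2c(c1)C(=O)C(C(=O)C(F)(F)F)[C@@H](c1ccc(OS(=O)(=O)c3ccc(C)cc3)cc1)O2
F2 | step 4 | 3-diazo derivative of 7 (C2 unchanged in space) | COC(=O)CCc1ccc2c(c1)C(=O)C(=[N+]=[N-])[C@@H](c1ccc(OS(=O)(=O)c3ccc(C)cc3)cc1)O2
F3 | step 4 | ring-contracted ketene, 3-(oxomethylidene)-2,3-dihydrobenzofuran (C2 unchanged in space) | COC(=O)CCc1ccc2c(c1)C(=C=O)[C@@H](c1ccc(OS(=O)(=O)c3ccc(C)cc3)cc1)O2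
F4 | step 4 | cis-(2S,3R) epimer of 10 | COC(=O)CCc1ccc2c(c1)[C@@H](C(=O)OC)[C@@H](c1ccc(OS(=O)(=O)c3ccc(C)cc3)cc1)O2
F5 | step 9 | (2S,3S) bis(S-ethyl thioester) corresponding to 12 | CCSC(=O)CCc1ccc2c(c1)[C@H](C(=O)SCC)[C@@H](c1ccc(OCOC)cc1)O2
F6 | step 9 | 2,4-bis(methoxymethoxy)phenylzinc chloride | Cl[Zn]c1ccc(OCOC)cc1OCOC
F7 | step 5 | (2S)-4'-bromo-6-(3-methoxy-3-oxopropyl)flavanone | COC(=O)CCc1ccc2c(c1)C(=O)C[C@@H](c1ccc(Br)cc1)O2
F8 | step 5 | (2S)-2-(4-bromophenyl)-4-methoxy-2H-chromene enol ether | COC(=O)CCc1ccc2c(c1)C(OC)=C[C@@H](c1ccc(Br)cc1)O2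
F9 | step 5 | (2R,3R)-3-[acetoxy(phenyl)-λ3-iodanyl]-2-(4-bromophenyl)-4,4-dimethoxychroman (iodine and aryl trans) | COC(=O)CCc1ccc2c(c1)C(OC)(OC)[C@H](I(OC(C)=O)c1ccccc1)[C@@H](c1ccc(Br)cc1)O2
F10 | step 5 | methyl (2S,3S)-2-(4-bromophenyl)-5-(3-methoxy-3-oxopropyl)-2,3-dihydro-1-benzofuran-3-carboxylate | COC(=O)CCc1ccc2c(c1)[C@H](C(=O)OC)[C@@H](c1ccc(Br)cc1)O2
F11 | step 5 | (2S,3S) 4'-pinacolboronate diester | COC(=O)CCc1ccc2c(c1)[C@H](C(=O)OC)[C@@H](c1ccc(cc1)B1OC(C)(C)C(C)(C)O1)O2
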